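**Retrosynthetic overview**
1. The ester C–O bond is made last. Before it, C3a–H, C3–OH and C4–H are all set from an α,β-epoxy ketone with SmI2; that ketone comes from the cross-conjugated dienone 14 by epoxidation of the ring-fusion enone and deconjugation of the other enone.
2. Enabling feature: C4, the oxygen-bearing carbon of the seven-membered ring, is bonded to ring-fusion carbon C3a, and C1 is γ to it through quaternary C8a. With C4 as a ketone this is the retron of a cyclopropyl ketone, i.e. a C1–C3a bond (three-membered ring C1/C8a/C3a) that is not in the target and is made only to be broken.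
3. Key disconnection: the cyclopropane σ-bond C1–C3a of bicyclo[5.1.0]octenone 11 is traded for the C1–C2 and C3–C3a bonds in a radical-relay formal [3+2] cycloaddition with 3-methylbut-1-yne, which brings in C2, C3 and the isopropyl group in one operation.
4. Ring order: seven-membered ring first ([4+3] cycloaddition on 2,5-dimethylfuran, then opening of the oxygen bridge to the achiral dienone 6); cyclopropane second (auxiliary-controlled, fixes C8a); five-membered ring third (key step).
5. Numbering is that of azulene: C3 carbinol carbon, C3a ring-fusion CH, C4 ester-bearing carbon, C6 methyl-bearing alkene carbon, C8a quaternary carbon.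

Key step: step 7

Assumption: the (R,R)-diol used in step 4 is taken to give the (1S,7R)-cyclopropane in step 5 by oxygen-directed delivery of the zinc carbenoid; if the sense of induction were the opposite, the (S,S)-diol would be used and nothing else would change.

**Step 1**
Reactants: 1 2,5-dimethylfuran; 2 1,1,3-trichloropropan-2-one
Product: 4 (1R,5S)-1,5-dimethyl-8-oxabicyclo[3.2.1]oct-6-en-3-one, via dichloro cycloadduct 3 (not isolated)
Conditions: Et3N, CF3CH2OH, 0 °C→rt; then Zn–Cu couple, NH4Cl, MeOH, rt
Reagents that add atoms: none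
Why: Base-induced loss of HCl from 2 gives the 1,3-dichloro-2-oxyallyl cation, which adds across C2/C5 of the furan in a [4+3] cycloaddition (only the cis-bridged bicycle can form, and it is meso once the halogens are gone), and zinc then removes both α-chlorine atoms by reductive dehalogenation of the α-halo ketone.

**Step 2**
Reactants: 4 (1R,5S)-1,5-dimethyl-8-oxabicyclo[3.2.1]oct-6-en-3-one
Product: 5 (1R,5S)-1,5-dimethyl-8-oxabicyclo[3.2.1]octan-3-one
Conditions: H2 (1 atm), 10% Pd/C, EtOAc, rt
Reagents that add atoms: none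
Why: Heterogeneous catalytic hydrogenation saturates the strained cis-disubstituted alkene while the ketone and the bridging ether are left alone, and no stereocentre changes.

**Step 3**
Reactants: 5 (1R,5S)-1,5-dimethyl-8-oxabicyclo[3.2.1]octan-3-one
Product: 6 3,6-dimethylcyclohepta-2,6-dien-1-one
Conditions: TMSOTf (3 equiv), Et3N (4 equiv), CH2Cl2, 0 °C→reflux; aq. NaHCO3
Reagents that add atoms: none
Why: Soft enolisation to the silyl enol ether and Lewis-acid-assisted β-elimination of the bridging oxygen, first on one side of the ketone and then (as the tertiary silyl ether) on the other, is an E1cB-type double elimination that should give the achiral cross-conjugated dienone.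

**Step 4**
Reactants: 6 3,6-dimethylcyclohepta-2,6-dien-1-one; 7 (1R,2R)-1,2-diphenylethane-1,2-diol
Product: 9 (2R,3R)-7,10-dimethyl-2,3-diphenyl-1,4-dioxaspiro[4.6]undeca-6,10-diene, via bis-silyl ether 8 (not isolated)
Conditions: iPrOSiMe3 (2.5 equiv), TMSOTf (5 mol %), CH2Cl2, −20 °C
Reagents that add atoms: none
Why: Aprotic, low-temperature silyl-transfer ketalisation forms the dioxolane without moving the enone double bonds out of conjugation, and the C2-symmetric auxiliary makes the two enone arms equivalent and their faces diastereotopic.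

**Step 5**
Reactants: 9 (2R,3R)-7,10-dimethyl-2,3-diphenyl-1,4-dioxaspiro[4.6]undeca-6,10-diene
Product: 10 (1S,7R,4'R,5'R)-4,7-dimethyl-4',5'-diphenylspiro[bicyclo[5.1.0]oct-3-ene-2,2'-[1,3]dioxolane]
Conditions: Zn–Cu couple, CH2I2 (1.2 equiv), Et2O, reflux
Reagents that add atoms: diiodomethane, ICI
Why: Simmons–Smith cyclopropanation in which the zinc carbenoid, held by the less hindered dioxolane oxygen, is delivered to one face of the adjacent electron-rich trisubstituted alkene, so the auxiliary sets both cyclopropane stereocentres (the later C3a and C8a) together, while a limiting amount of carbenoid favours reaction of only one alkene.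

**Step 6**
Reactants: 10 (1S,7R,4'R,5'R)-4,7-dimethyl-4',5'-diphenylspiro[bicyclo[5.1.0]oct-3-ene-2,2'-[1,3]dioxolane]
Product: 11 (1S,7R)-4,7-dimethylbicyclo[5.1.0]oct-3-en-2-one
Conditions: 1 M aq. HCl, THF/MeOH, rt
Reagents that add atoms: water, O
Why: Acid-catalysed hydrolysis of the allylic ketal returns the conjugated ketone without touching the cyclopropane stereocentres and releases the auxiliary diol for reuse.

**Step 7**
Reactants: 11 (1S,7R)-4,7-dimethylbicyclo[5.1.0]oct-3-en-2-one; 12 3-methylbut-1-yne
Product: 13 (3aR,8aR)-6,8a-dimethyl-3-(propan-2-yl)-3a,7,8,8a-tetrahydroazulen-4(1H)-one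
Conditions: SmI2 (20 mol %), Sm metal (20 mol %), 12 (6 equiv), THF, 55 °C, sealed tube
Reagents that add atoms: none
Why: Electron transfer from SmI2 to the enone carbonyl gives a samarium ketyl whose cyclopropylcarbinyl-type fragmentation breaks the external C1–C3a bond to a trivalent-samarium dienolate and a primary C1 radical; the radical adds to the unsubstituted alkyne terminus (C1–C2 bond), the vinyl radical at C3 closes on enolate carbon C3a (C3–C3a bond), and back electron transfer from the new ketyl returns divalent samarium, so the metal is catalytic. The closest known reaction type is the SmI2-catalysed radical-relay formal [3+2] coupling of aryl and of bicyclic alkyl cyclopropyl ketones with alkynes to give cyclopentenes. The cyclopentene ring closes by a 5-exo-trig radical cyclisation onto the enolate. C3a is formed with its hydrogen cis to the C8a methyl group because the three-atom tether can reach only the face of C3a on which C1 already sits; this centre is cleared again in step 8, and C8a is carried through unchanged. The step needs cleavage of the external cyclopropane bond and not the ring-fusion bond (secured by its better overlap with the carbonyl π system in the cis-fused bicycle), addition at the terminal alkyne carbon (sterics and the more substituted vinyl radical), and capture by the alkyne ahead of hydrogen abstraction from THF (large excess of alkyne; Sm metal returns trivalent samarium that leaves the cycle).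

**Step 8**
Reactants: 13 (3aR,8aR)-6,8a-dimethyl-3-(propan-2-yl)-3a,7,8,8a-tetrahydroazulen-4(1H)-one
Product: 14 (8aR)-6,8a-dimethyl-3-(propan-2-yl)-2,7,8,8a-tetrahydroazulen-4(1H)-one
Conditions: DBU (0.3 equiv), CH2Cl2, rt
Reagents that add atoms: none
Why: Base-catalysed isomerisation of the β,γ-unsaturated ketone through the extended dienolate (C3a–H is both α to the ketone and allylic) moves the ring double bond into conjugation as the more stable tetrasubstituted enone and removes the C3a stereocentre.

**Step 9**
Reactants: 14 (8aR)-6,8a-dimethyl-3-(propan-2-yl)-2,7,8,8a-tetrahydroazulen-4(1H)-one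
Product: 15 (3R,3aR,8aR)-3,3a-epoxy-6,8a-dimethyl-3-(propan-2-yl)-2,3,3a,7,8,8a-hexahydroazulen-4(1H)-one
Conditions: dimethyldioxirane (1.1 equiv, acetone solution), CH2Cl2, 0 °C
Reagents that add atoms: dimethyldioxirane, CC1(C)OO1
Why: Electrophilic epoxidation by the dioxirane should pick the tetrasubstituted C3=C3a bond, the more electron-rich of the two enone double bonds, and attack anti to the axial C8a methyl group that shields the other face, which sets C3 and C3a with the oxygen trans to that methyl group.

**Step 10**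
Reactants: 15 (3R,3aR,8aR)-3,3a-epoxy-6,8a-dimethyl-3-(propan-2-yl)-2,3,3a,7,8,8a-hexahydroazulen-4(1H)-one
Product: 17 (3R,3aR,8aS)-3,3a-epoxy-6,8a-dimethyl-3-(propan-2-yl)-2,3,3a,5,8,8a-hexahydroazulen-4(1H)-one, via potassium dienolate 16 (not isolated)
Conditions: KOtBu (1.5 equiv), tBuOH/THF, 0 °C; inverse quench into AcOH/H2O, 0 °C
Reagents that add atoms: none
Why: Deconjugation by kinetic α-protonation of an extended dienolate: with C3a fully substituted only γ-deprotonation is possible, the thermodynamic endocyclic potassium dienolate forms, and the fast acid quench protonates it at C5 to leave the C6=C7 double bond, with no stereocentre touched.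

**Step 11**
Reactants: 17 (3R,3aR,8aS)-3,3a-epoxy-6,8a-dimethyl-3-(propan-2-yl)-2,3,3a,5,8,8a-hexahydroazulen-4(1H)-one
Product: 19 (3R,3aR,4R,8aS)-6,8a-dimethyl-3-(propan-2-yl)-1,2,3,3a,4,5,8,8a-octahydroazulene-3,4-diol, via hydroxy ketone 18 (not isolated)
Conditions: SmI2 (2.5 equiv), THF/MeOH (10:1), −78 °C; then SmI2 (3 equiv), −78→0 °C
Reagents that add atoms: none
Why: SmI2 cleaves the C3a–O bond of the α,β-epoxy ketone to a samarium enolate that methanol protonates kinetically at C3a from the face of the C3 alkoxide (opposite to the isopropyl and C8a methyl groups), which gives the trans ring fusion, and further SmI2/MeOH reduces the β-hydroxy ketone through its samarium chelate, which holds the C4 oxygen on the face of the C3 oxygen so that C4 takes its hydrogen on the methyl face and the equatorial, more stable alcohol results.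

**Step 12**
Reactants: 19 (3R,3aR,4R,8aS)-6,8a-dimethyl-3-(propan-2-yl)-1,2,3,3a,4,5,8,8a-octahydroazulene-3,4-diol; 20 3,4-dimethoxybenzoyl chloride
Product: 21 (3R,3aR,4R,8aS)-3-hydroxy-6,8a-dimethyl-3-(propan-2-yl)-1,2,3,3a,4,5,8,8a-octahydroazulen-4-yl 3,4-dimethoxybenzoate
Conditions: 20 (1.5 equiv), Et3N, DMAP (0.2 equiv), CH2Cl2, 0 °C→rt
Reagents that add atoms: none
Why: DMAP-catalysed acylation (nucleophilic acyl transfer) esterifies the secondary C4 hydroxyl while the tertiary C3 hydroxyl is too hindered to react, and no stereocentre changes.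

**Compound list**
1 | 2,5-dimethylfuran | Cc1ccc(C)o1 | starting material
2 | 1,1,3-trichloropropan-2-one | ClCC(=O)C(Cl)Cl | starting material
3 | 2,4-dichloro-1,5-dimethyl-8-oxabicyclo[3.2.1]oct-6-en-3-one (cis-bridged; mixture of epimers at the two CHCl carbons) | C[C@]12C(Cl)C(=O)C(Cl)[C@](C)(O1)C=C2 | intermediate
4 | (1R,5S)-1,5-dimethyl-8-oxabicyclo[3.2.1]oct-6-en-3-one (meso) | C[C@]12CC(=O)C[C@](C)(O1)C=C2 | intermediate
5 | (1R,5S)-1,5-dimethyl-8-oxabicyclo[3.2.1]octan-3-one (meso) | C[C@]12CC(=O)C[C@](C)(O1)CC2 | intermediate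
6 | 3,6-dimethylcyclohepta-2,6-dien-1-one | O=C1C=C(C)CCC(C)=C1 | intermediate
7 | (1R,2R)-1,2-diphenylethane-1,2-diol | O[C@H](c1ccccc1)[C@H](O)c1ccccc1 | starting material
8 | (1R,2R)-1,2-diphenyl-1,2-bis(trimethylsilyloxy)ethane | C[Si](C)(C)O[C@H](c1ccccc1)[C@H](O[Si](C)(C)C)c1ccccc1 | intermediate
9 | (2R,3R)-7,10-dimethyl-2,3-diphenyl-1,4-dioxaspiro[4.6]undeca-6,10-diene | CC1=CC2(O[C@H](c3ccccc3)[C@@H](c3ccccc3)O2)C=C(C)CC1 | intermediate
10 | (1S,7R,4'R,5'R)-4,7-dimethyl-4',5'-diphenylspiro[bicyclo[5.1.0]oct-3-ene-2,2'-[1,3]dioxolane] | CC1=CC4(O[C@H](c3ccccc3)[C@@H](c3ccccc3)O4)[C@H]2C[C@@]2(C)CC1 | intermediate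
11 | (1S,7R)-4,7-dimethylbicyclo[5.1.0]oct-3-en-2-one | O=C1C=C(C)CC[C@]2(C)C[C@H]12 | intermediate
12 | 3-methylbut-1-yne | C#CC(C)C | starting material
13 | (3aR,8aR)-6,8a-dimethyl-3-(propan-2-yl)-3a,7,8,8a-tetrahydroazulen-4(1H)-one | O=C1C=C(C)CC[C@]2(C)CC=C(C(C)C)[C@H]12 | intermediate
14 | (8aR)-6,8a-dimethyl-3-(propan-2-yl)-2,7,8,8a-tetrahydroazulen-4(1H)-one | O=C1C=C(C)CC[C@]2(C)CCC(C(C)C)=C12 | intermediate
15 | (3R,3aR,8aR)-3,3a-epoxy-6,8a-dimethyl-3-(propan-2-yl)-2,3,3a,7,8,8a-hexahydroazulen-4(1H)-one | O=C1C=C(C)CC[C@]2(C)CC[C@]3(C(C)C)O[C@]123 | intermediate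
16 | potassium (3R,3aS,8aS)-3,3a-epoxy-6,8a-dimethyl-3-(propan-2-yl)-1,2,3,3a,8,8a-hexahydroazulen-4-olate | [K+].[O-]C1=CC(C)=CC[C@]2(C)CC[C@]3(C(C)C)O[C@]123 | intermediate
17 | (3R,3aR,8aS)-3,3a-epoxy-6,8a-dimethyl-3-(propan-2-yl)-2,3,3a,5,8,8a-hexahydroazulen-4(1H)-one | O=C1CC(C)=CC[C@]2(C)CC[C@]3(C(C)C)O[C@]123 | intermediate
18 | (3R,3aS,8aS)-3-hydroxy-6,8a-dimethyl-3-(propan-2-yl)-2,3,3a,5,8,8a-hexahydroazulen-4(1H)-one | O=C1CC(C)=CC[C@]2(C)CC[C@@](O)(C(C)C)[C@@H]12 | intermediate
19 | (3R,3aR,4R,8aS)-6,8a-dimethyl-3-(propan-2-yl)-1,2,3,3a,4,5,8,8a-octahydroazulene-3,4-diol | O[C@@H]1CC(C)=CC[C@]2(C)CC[C@@](O)(C(C)C)[C@@H]12 | intermediate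
20 | 3,4-dimethoxybenzoyl chloride | COc1ccc(C(Cl)=O)cc1OC | starting material
21 | (3R,3aR,4R,8aS)-3-hydroxy-6,8a-dimethyl-3-(propan-2-yl)-1,2,3,3a,4,5,8,8a-octahydroazulen-4-yl 3,4-dimethoxybenzoate | COc1ccc(C(=O)O[C@@H]2CC(C)=CC[C@]3(C)CC[C@@](O)(C(C)C)[C@@H]23)cc1OC | target

**Step count and risks**
Total step count: 12. Longest linear sequence: 12 steps (1 → 21).

Steps most likely to fail:

Step 7. The conjugated cyclopropyl ketone may be lost to reductive dimerisation of its radical anion, or the C1 radical may abstract hydrogen from THF faster than it adds to the unactivated alkyl alkyne, so that the catalyst stalls. The fallback sets out from dienone 6 and builds the same ring by conjugate addition and aldol condensation instead. The Grignard reagent from 2-(2-bromoethyl)-2-(propan-2-yl)-1,3-dioxolane F1 (made from 4-methylpent-1-en-3-one, HBr and ethane-1,2-diol) would be added to 6 in a copper-catalysed asymmetric conjugate addition (Cu(OTf)2, chiral phosphoramidite ligand, Et2O, −30 °C). This desymmetrises the dienone and should set the quaternary centre in (6R)-3,6-dimethyl-6-{2-[2-(propan-2-yl)-1,3-dioxolan-2-yl]ethyl}cyclohept-2-en-1-one F2. Aqueous HCl would free the diketone (6R)-3,6-dimethyl-6-(4-methyl-3-oxopentyl)cyclohept-2-en-1-one F3, and KOH/MeOH would close it by intramolecular aldol condensation. The route is rejoined at dienone 14.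

Step 9. Site selectivity between the two enone double bonds may be poor, or the second double bond may be oxidised as well. The fallback sets out from 14. The less hindered C5=C6 enone would be reduced by conjugate hydride delivery with [(Ph3P)CuH]6 to (8aR)-6,8a-dimethyl-3-(propan-2-yl)-2,5,6,7,8,8a-hexahydroazulen-4(1H)-one F4 (C6 epimers, both usable). The one enone left would then be epoxidised with alkaline hydrogen peroxide (Weitz–Scheffer, again anti to the C8a methyl group) to (3R,3aR,8aR)-3,3a-epoxy-6,8a-dimethyl-3-(propan-2-yl)octahydroazulen-4(1H)-one F5. Dehydrogenation with IBX in DMSO on the only enolisable side of the ketone would restore the C5=C6 bond. The route is rejoined at epoxy dienone 15.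

Step 10. Deconjugation may be incomplete, the double bond may move back into conjugation during the quench, or the base may attack the epoxy ketone. The fallback sets out from 15 and separates enolisation from protonation. Soft enolisation with TBSOTf/Et3N (CH2Cl2, −78 °C) can only give the extended silyl dienol ether tert-butyl{[(3R,3aR,8aS)-3,3a-epoxy-6,8a-dimethyl-3-(propan-2-yl)-1,2,3,3a,8,8a-hexahydroazulen-4-yl]oxy}dimethylsilane F6, which can be purified. Protodesilylation at low temperature (TBAF, AcOH, THF, −78 °C) would then protonate C5 kinetically. The route is rejoined at 17.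

Further compounds
F1 | step 7 | 2-(2-bromoethyl)-2-(propan-2-yl)-1,3-dioxolane | CC(C)C1(CCBr)OCCO1
F2 | step 7 | (6R)-3,6-dimethyl-6-{2-[2-(propan-2-yl)-1,3-dioxolan-2-yl]ethyl}cyclohept-2-en-1-one | O=C1C=C(C)CC[C@](C)(CCC2(C(C)C)OCCO2)C1
F3 | step 7 | (6R)-3,6-dimethyl-6-(4-methyl-3-oxopentyl)cyclohept-2-en-1-one | O=C1C=C(C)CC[C@](C)(CCC(=O)C(C)C)C1
F4 | step 9 | (8aR)-6,8a-dimethyl-3-(propan-2-yl)-2,5,6,7,8,8a-hexahydroazulen-4(1H)-one (C6 epimers) | O=C1CC(C)CC[C@]2(C)CCC(C(C)C)=C12
F5 | step 9 | (3R,3aR,8aR)-3,3a-epoxy-6,8a-dimethyl-3-(propan-2-yl)octahydroazulen-4(1H)-one (C6 epimers) | O=C1CC(C)CC[C@]2(C)CC[C@]3(C(C)C)O[C@]123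
F6 | step 10 | tert-butyl{[(3R,3aR,8aS)-3,3a-epoxy-6,8a-dimethyl-3-(propan-2-yl)-1,2,3,3a,8,8a-hexahydroazulen-4-yl]oxy}dimethylsilane | CC(C)(C)[Si](C)(C)OC1=CC(C)=CC[C@]2(C)CC[C@]3(C(C)C)O[C@]123
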